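**Plan**

1. Phenanthrene numbering is used (C1 C=O, C2 OMe, C3 N, C4 C(Me)–O, C9 C=O, C10 H2). Retrosynthetic cuts, in order: the aminal C–O and C–N bonds (together with unmasking of the C8 phenol and C9 ketone), C4–CH3, C1–C10a (ring A), C4–C4a (aryl to four-membered ring), then C5–C6 and C7–C8 (ring C).
2. Forward: ring C is annulated onto a brominated salicylate (ring B); the derived naphthyllithium adds to an aminosquarate; ring expansion forms ring A; methyl is added at C4; one acid operation closes the pyrrolidine and oxazolidine rings and frees the C8 phenol and C9 ketone.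
3. Enabling feature: ring A holds O at C1 and C4, OMe at C2 and N at C3, the contiguous O/OMe/N/O pattern of a 3-amino-4-methoxycyclobutenedione, and is fused to the naphthalene across C4a–C10a.
4. Stereochemistry: C4 (R) is created by methyl addition to the C4 carbonyl, the (S)-1-(4-methoxyphenyl)ethyl group on nitrogen turning the C4 epimers into separable diastereomers; the aminal carbon (S) is then dictated by C4 in the reversible N,O-acetal closure.

Key step: step 9

Assumption: the 10H-9-keto tautomer drawn for the target (C9=O chelated by the C8 hydroxyl, C4a=C10a conjugated with C1=O) is taken to be the stable form, so the 9-phenanthrol freed in the last step should convert into it spontaneously.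
Assumption: the sense of the facial bias exerted by the N-benzylic group in step 10 cannot be predicted securely; the route is committed to the (S)-amine and takes on the (4R)-epimer after chromatographic separation, whichever epimer predominates.
Abbreviations in names: Am = (4,4-dimethoxybutyl)[(1S)-1-(4-methoxyphenyl)ethyl]amino; MOM = methoxymethyl.

**Route**

Step 1
Reactants: 1 methyl 2-hydroxy-6-methylbenzoate
Product: 2 methyl 3-bromo-6-hydroxy-2-methylbenzoate
Conditions: NBS (1.0 equiv), MeCN, 0 °C to rt, dark
Reagents that add atoms: N-bromosuccinimide, O=C1CCC(=O)N1Br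
Why: Electrophilic aromatic bromination of a salicylate goes para to the hydroxyl, and that carbon is also ortho to the methyl group and meta to the ester, so all three substituents direct bromine to the carbon that becomes C4a.

Step 2
Reactants: 2 methyl 3-bromo-6-hydroxy-2-methylbenzoate
Product: 3 methyl 3-bromo-6-(methoxymethoxy)-2-methylbenzoate
Conditions: NaH, MOMCl, DMF, 0 °C
Reagents that add atoms: chloromethyl methyl ether, COCCl
Why: Williamson-type O-alkylation of the phenoxide masks the acidic hydroxyl before the lateral lithiation.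

Step 3
Reactants: 3 methyl 3-bromo-6-(methoxymethoxy)-2-methylbenzoate
Product: 4 methyl 3-bromo-6-(methoxymethoxy)-2-(2-oxopropyl)benzoate
Conditions: LiN(iPr)2 (1.2 equiv), THF, −78 °C; then MeC(O)N(OMe)Me, −78 °C; aq NH4Cl
Reagents that add atoms: N-methoxy-N-methylacetamide, CC(=O)N(C)OC
Why: Lateral (benzylic) lithiation of an ortho-toluate whose ester is too hindered by its two ortho substituents to self-condense at −78 °C, followed by Weinreb amide acylation that stops at the methyl ketone, is standard, and a lithium amide does not exchange the aryl bromide.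

Step 4
Reactants: 4 methyl 3-bromo-6-(methoxymethoxy)-2-(2-oxopropyl)benzoate
Product: 6 5-bromo-3-methoxynaphthalene-1,8-diol, via 5-bromo-8-(methoxymethoxy)naphthalene-1,3-diol 5 (not isolated)
Conditions: NaOMe (3 equiv), MeOH, 65 °C, N2; then HCl in MeOH (excess), 65 °C
Reagents that add atoms: methanol, CO
Why: Intramolecular Claisen (Dieckmann-type) condensation of the methyl ketone enolate onto the aryl ester closes ring C as an aromatic naphthalene-1,3-diol (any enol lactone is reopened by methoxide), and methanolic HCl then etherifies only the 3-hydroxyl through its non-conjugated keto tautomer, the known selectivity of naphthalene-1,3-diols, while cleaving the MOM ether.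

Step 5
Reactants: 6 5-bromo-3-methoxynaphthalene-1,8-diol
Product: 7 5-bromo-3-methoxy-1,8-bis(methoxymethoxy)naphthalene
Conditions: NaH (2.5 equiv), MOMCl (2.5 equiv), DMF, 0 °C to rt
Reagents that add atoms: chloromethyl methyl ether, COCCl
Why: Double O-alkylation of the peri-diol gives acid-labile ethers that tolerate organolithium reagents, heat and the later methyl addition.

Step 6
Reactants: 8 (S)-1-(4-methoxyphenyl)ethylamine; 9 4-chloro-1,1-dimethoxybutane
Product: 10 (1S)-N-(4,4-dimethoxybutyl)-1-(4-methoxyphenyl)ethanamine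
Conditions: 8 (2 equiv), K2CO3, NaI (catalytic), MeCN, 80 °C
Reagents that add atoms: none
Why: Finkelstein-assisted SN2 N-alkylation of the primary amine, with the α-branched amine in excess to limit dialkylation, leaves the base-stable acetal and the stereocentre untouched.

Step 7
Reactants: 10 (1S)-N-(4,4-dimethoxybutyl)-1-(4-methoxyphenyl)ethanamine; 11 dimethyl squarate
Product: 12 3-Am-4-methoxycyclobut-3-ene-1,2-dione (squaramate)
Conditions: MeOH, rt to 40 °C
Reagents that add atoms: none
Why: Addition–elimination of a secondary amine on dimethyl squarate stops at the monoamide ester because the vinylogous amide formed deactivates the remaining methoxy group.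

Step 8
Reactants: 7 5-bromo-3-methoxy-1,8-bis(methoxymethoxy)naphthalene; 12 3-Am-4-methoxycyclobut-3-ene-1,2-dione
Product: 14 3-Am-4-hydroxy-2-methoxy-4-[7-methoxy-4,5-bis(methoxymethoxy)naphthalen-1-yl]cyclobut-2-en-1-one (both carbinol epimers), via [7-methoxy-4,5-bis(methoxymethoxy)naphthalen-1-yl]lithium 13 (not isolated)
Conditions: 7, n-BuLi (1.05 equiv), THF, −78 °C; then 12 in THF, −78 °C; aq NH4Cl
Reagents that add atoms: none
Why: Bromine–lithium exchange outruns ortho-lithiation at −78 °C, and the aryllithium adds 1,2 to the squaramate carbonyl that is only a vinylogous ester (the one next to the amino-bearing carbon) in preference to the vinylogous amide carbonyl, the usual regiochemistry of organolithium additions to squaric acid derivatives; the carbinol configuration is irrelevant because that carbon becomes sp2.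

Step 9
Reactants: 14 3-Am-4-hydroxy-2-methoxy-4-[7-methoxy-4,5-bis(methoxymethoxy)naphthalen-1-yl]cyclobut-2-en-1-one
Product: 17 3-Am-2,6-dimethoxy-8,9-bis(methoxymethoxy)phenanthrene-1,4-dione, via naphthyl vinylketene 15 (not isolated), via 3-Am-phenanthrene-1,4-diol 16 (not isolated)
Conditions: p-xylene, 138 °C, N2; then Ag2O, CH2Cl2, rt
Reagents that add atoms: none
Why: Heating opens the cyclobutenone by conrotatory 4π-electrocyclic cleavage of the C(=O)–C(OH) bond, the hydroxyl rotating outward so that the naphthyl group ends cis to the ketene in vinylketene 15. The ketene carbon then bonds to the free ortho carbon of the naphthalene (C10a) in a thermal disrotatory 6π-electrocyclisation that closes six-membered ring A, and tautomerisation gives hydroquinone 16, which Ag2O oxidises to quinone 17. This is the Moore rearrangement of 4-aryl-4-hydroxycyclobutenones, well established for squarate-derived substrates. No stereocentre is formed, and the carbinol centre of 14 is lost. The selectivity needed is regiochemical: the other ortho position of the naphthyl group is a ring-fusion carbon, so only C10a can be attacked, and because the aryl group sits on the carbon next to the amino-bearing carbon, nitrogen must end at C3 and methoxy at C2. Outward rotation of the oxygen donor, the known torquoselectivity, disfavours the alternative hydroxyl-to-ketene closure to a butenolide.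

Step 10
Reactants: 17 3-Am-2,6-dimethoxy-8,9-bis(methoxymethoxy)phenanthrene-1,4-dione
Product: 18 (4R)-3-Am-4-hydroxy-2,6-dimethoxy-8,9-bis(methoxymethoxy)-4-methylphenanthren-1(4H)-one
Conditions: MeLi (1.2 equiv), THF, −78 °C; aq NH4Cl; chromatographic separation of the C4 epimers
Reagents that add atoms: methyllithium, [Li]C
Why: 1,2-Addition of methyllithium to a quinone carbonyl (quinol synthesis) is expected at C4, which is only a vinylogous ester carbonyl (MeO–C2=C3–C4=O) and whose bay strain is relieved on becoming sp3, in preference to C1, which is deactivated as a vinylogous amide (N–C3=C2–C1=O); the (S)-benzylic group on the neighbouring nitrogen makes the two faces of C4=O diastereotopic, and whatever bias it exerts, the C4 epimers are diastereomers from which the (4R)-carbinol is separated.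

Step 11
Reactants: 18 (4R)-3-Am-4-hydroxy-2,6-dimethoxy-8,9-bis(methoxymethoxy)-4-methylphenanthren-1(4H)-one
Product: 20 CNP0528850.1 (target; 4R and aminal S), via 9-hydroxyphenanthren-1-one tautomer 19 (not isolated)
Conditions: TFA–CH2Cl2–H2O (20:78:2), anisole (10 equiv), 0 °C to rt; aq NaHCO3
Reagents that add atoms: none
Why: In acid the 4-methoxy-α-methylbenzyl group leaves nitrogen as a stabilised cation (trapped by anisole), the freed N–H vinylogous amide condenses with the unmasked aldehyde to a cyclic N-acyliminium ion that the C4 hydroxyl captures (N,O-acetalisation), and both MOM ethers hydrolyse; the reversible acetal closure should settle on the (S) aminal, whose hydrogen is cis to the C4 methyl, because only this arrangement keeps the acetal oxygen on one face of the planar N–C3 vinylogous amide in both five-membered rings, and the freed 9-phenanthrol 19 then tautomerises to the chelated 10H-9-ketone 20.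

**Compound list**

1 | methyl 2-hydroxy-6-methylbenzoate | COC(=O)c1c(C)cccc1O | starting material
2 | methyl 3-bromo-6-hydroxy-2-methylbenzoate | COC(=O)c1c(C)c(Br)ccc1O | intermediate
3 | methyl 3-bromo-6-(methoxymethoxy)-2-methylbenzoate | COCOc1ccc(Br)c(C)c1C(=O)OC | intermediate
4 | methyl 3-bromo-6-(methoxymethoxy)-2-(2-oxopropyl)benzoate | COCOc1ccc(Br)c(CC(C)=O)c1C(=O)OC | intermediate
5 | 5-bromo-8-(methoxymethoxy)naphthalene-1,3-diol | COCOc1ccc(Br)c2cc(O)cc(O)c12 | intermediate
6 | 5-bromo-3-methoxynaphthalene-1,8-diol | COc1cc(O)c2c(O)ccc(Br)c2c1 | intermediate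
7 | 5-bromo-3-methoxy-1,8-bis(methoxymethoxy)naphthalene | COCOc1cc(OC)cc2c(Br)ccc(OCOC)c12 | intermediate
8 | (S)-1-(4-methoxyphenyl)ethylamine | C[C@H](N)c1ccc(OC)cc1 | starting material
9 | 4-chloro-1,1-dimethoxybutane (4-chlorobutanal dimethyl acetal) | COC(CCCCl)OC | starting material
10 | (1S)-N-(4,4-dimethoxybutyl)-1-(4-methoxyphenyl)ethanamine | COC(OC)CCCN[C@@H](C)c1ccc(OC)cc1 | intermediate
11 | dimethyl squarate (3,4-dimethoxycyclobut-3-ene-1,2-dione) | COC1=C(OC)C(=O)C1=O | starting material
12 | 3-{(4,4-dimethoxybutyl)[(1S)-1-(4-methoxyphenyl)ethyl]amino}-4-methoxycyclobut-3-ene-1,2-dione | COC1=C(N(CCCC(OC)OC)[C@@H](C)c2ccc(OC)cc2)C(=O)C1=O | intermediate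
13 | [7-methoxy-4,5-bis(methoxymethoxy)naphthalen-1-yl]lithium | [Li]c1ccc(OCOC)c2c(OCOC)cc(OC)cc12 | intermediate
14 | 3-Am-4-hydroxy-2-methoxy-4-[7-methoxy-4,5-bis(methoxymethoxy)naphthalen-1-yl]cyclobut-2-en-1-one, both epimers at the carbinol carbon | O=C1C(OC)=C(N(CCCC(OC)OC)[C@@H](C)c2ccc(OC)cc2)C1(O)c1ccc(OCOC)c2c(OCOC)cc(OC)cc12 | intermediate
15 | 3-Am-4-hydroxy-2-methoxy-4-[7-methoxy-4,5-bis(methoxymethoxy)naphthalen-1-yl]buta-1,3-dien-1-one (vinylketene, naphthyl cis to the ketene carbon) | O=C=C(OC)/C(N(CCCC(OC)OC)[C@@H](C)c1ccc(OC)cc1)=C(\c1ccc(OCOC)c2c(OCOC)cc(OC)cc12)O | intermediate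
16 | 3-Am-2,6-dimethoxy-8,9-bis(methoxymethoxy)phenanthrene-1,4-diol | COc1c(N(CCCC(OC)OC)[C@@H](C)c2ccc(OC)cc2)c(O)c2c(cc(OCOC)c3c(OCOC)cc(OC)cc23)c1O | intermediate
17 | 3-Am-2,6-dimethoxy-8,9-bis(methoxymethoxy)phenanthrene-1,4-dione | COC1=C(N(CCCC(OC)OC)[C@@H](C)c2ccc(OC)cc2)C(=O)c2c(cc(OCOC)c3c(OCOC)cc(OC)cc23)C1=O | intermediate
18 | (4R)-3-Am-4-hydroxy-2,6-dimethoxy-8,9-bis(methoxymethoxy)-4-methylphenanthren-1(4H)-one | COC1=C(N(CCCC(OC)OC)[C@@H](C)c2ccc(OC)cc2)[C@@](O)(C)c2c(cc(OCOC)c3c(OCOC)cc(OC)cc23)C1=O | intermediate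
19 | 9-hydroxy tautomer of the target: (4R)-8,9-dihydroxy-2,6-dimethoxy-4-methylphenanthren-1(4H)-one whose C3 nitrogen and C4 oxygen are joined through N1 and C2 (S) of a pyrrolidine ring | COC1=C2N3CCC[C@@H]3O[C@]2(C)c2c(cc(O)c3c(O)cc(OC)cc23)C1=O | intermediate
20 | CNP0528850.1: (4R)-8-hydroxy-2,6-dimethoxy-4-methyl-10H-phenanthrene-1,9-dione whose C3 nitrogen and C4 oxygen are joined through N1 and C2 (S) of a pyrrolidine ring (N,O-acetal) | COC1=C2N3CCC[C@@H]3O[C@]2(C)C2=C(CC(=O)c3c(O)cc(OC)cc32)C1=O | target

**Step count and risks**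

Total step count: 11. Longest linear sequence: 9 steps (steps 1 to 5 and 8 to 11).

Steps most likely to fail:

1. Step 10. The methyl nucleophile may attack C1 instead of C4 if the crowded amino group twists out of conjugation and no longer deactivates C1. Single-electron reduction of the quinone may compete, and facial discrimination may be poor. The fallback sets out from 14 and returns at 20.
   - The carbinol of 14 would be silylated (TBSOTf, 2,6-lutidine) to the 4-(tert-butyldimethylsilyloxy)cyclobutenone F1.
   - The thermolysis of step 9, without oxidant, should give the 4-silyloxyphenanthren-1-ol F2, since Moore rearrangement of 4-silyloxycyclobutenones gives monoprotected hydroquinones.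
   - O-Methylation (Me2SO4, K2CO3, acetone) would give the 1-methyl ether F3, and Bu4NF would free the phenanthren-4-ol F4.
   - PhI(OAc)2 in MeOH would oxidise this para-methoxyphenol to the quinone monoketal F5, whose only carbonyl is C4.
   - MeLi addition and separation of the epimers would give the (4R)-carbinol ketal F6, which under the conditions of step 11 also loses the ketal and delivers 20.

2. Step 11. Several acid-driven events must coincide. The C4 configuration may erode through reversible ionisation of the C4–O bond once the electron-releasing C9 oxygen is free. The liberated formaldehyde or benzylic cation may alkylate the electron-rich product, and cleavage of the N-benzylic group may lag behind. The fallback sets out from 6 and returns at 20.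
   - The peri-diol would be benzylated (BnBr, K2CO3, DMF) to 1,8-bis(benzyloxy)-5-bromo-3-methoxynaphthalene F7.
   - F7 would be taken through the operations of steps 8, 9 and 10 to the bis(benzyloxy) cyclobutenone F8, the bis(benzyloxy) quinone F9 and the (4R)-bis(benzyloxy) carbinol F10.
   - TFA and anisole in CH2Cl2 would then remove the N-benzylic group and close the N,O-acetal while the benzyl ethers stay, giving the bis(benzyl) ether F11 of 19 with ring B still aromatic and no formaldehyde released.
   - Neutral hydrogenolysis (H2, Pd/C, EtOAc) would finally free both phenols to give 19, which tautomerises to 20.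

3. Step 8. The bulky N-substituents may shield the carbonyl next to the amino-bearing carbon, so that addition is slow or goes to the other carbonyl. The waiting aryllithium may also isomerise by proton transfer to an ortho-lithiated species. The fallback sets out from bromide 7 (as aryllithium 13) and squarate 11, and returns at 14.
   - Aryllithium 13 would be added to dimethyl squarate 11 itself, whose carbonyls are equivalent and unhindered, to give the 4-hydroxy-2,3-dimethoxy-4-naphthylcyclobutenone F12.
   - Amine 10 would then displace the C3 methoxy group (the β-carbon of the vinylogous ester) by addition–elimination in MeOH, which places nitrogen next to the carbinol carbon and gives 14.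

**Further compounds**

F1 | step 10 | 3-Am-4-(tert-butyldimethylsilyloxy)-2-methoxy-4-[7-methoxy-4,5-bis(methoxymethoxy)naphthalen-1-yl]cyclobut-2-en-1-one | O=C1C(OC)=C(N(CCCC(OC)OC)[C@@H](C)c2ccc(OC)cc2)C1(O[Si](C)(C)C(C)(C)C)c1ccc(OCOC)c2c(OCOC)cc(OC)cc12
F2 | step 10 | 3-Am-4-(tert-butyldimethylsilyloxy)-2,6-dimethoxy-8,9-bis(methoxymethoxy)phenanthren-1-ol | COc1c(N(CCCC(OC)OC)[C@@H](C)c2ccc(OC)cc2)c(O[Si](C)(C)C(C)(C)C)c2c(cc(OCOC)c3c(OCOC)cc(OC)cc23)c1O
F3 | step 10 | 3-Am-4-(tert-butyldimethylsilyloxy)-1,2,6-trimethoxy-8,9-bis(methoxymethoxy)phenanthrene | COc1c(N(CCCC(OC)OC)[C@@H](C)c2ccc(OC)cc2)c(O[Si](C)(C)C(C)(C)C)c2c(cc(OCOC)c3c(OCOC)cc(OC)cc23)c1OC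
F4 | step 10 | 3-Am-1,2,6-trimethoxy-8,9-bis(methoxymethoxy)phenanthren-4-ol | COc1c(N(CCCC(OC)OC)[C@@H](C)c2ccc(OC)cc2)c(O)c2c(cc(OCOC)c3c(OCOC)cc(OC)cc23)c1OC
F5 | step 10 | 3-Am-1,1,2,6-tetramethoxy-8,9-bis(methoxymethoxy)phenanthren-4(1H)-one | COC1=C(N(CCCC(OC)OC)[C@@H](C)c2ccc(OC)cc2)C(=O)c2c(cc(OCOC)c3c(OCOC)cc(OC)cc23)C1(OC)OC
F6 | step 10 | (4R)-3-Am-1,1,2,6-tetramethoxy-8,9-bis(methoxymethoxy)-4-methyl-1,4-dihydrophenanthren-4-ol | COC1=C(N(CCCC(OC)OC)[C@@H](C)c2ccc(OC)cc2)[C@@](O)(C)c2c(cc(OCOC)c3c(OCOC)cc(OC)cc23)C1(OC)OC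
F7 | step 11 | 1,8-bis(benzyloxy)-5-bromo-3-methoxynaphthalene | COc1cc(OCc2ccccc2)c2c(OCc3ccccc3)ccc(Br)c2c1
F8 | step 11 | 3-Am-4-[4,5-bis(benzyloxy)-7-methoxynaphthalen-1-yl]-4-hydroxy-2-methoxycyclobut-2-en-1-one, both carbinol epimers | O=C1C(OC)=C(N(CCCC(OC)OC)[C@@H](C)c2ccc(OC)cc2)C1(O)c1ccc(OCc2ccccc2)c2c(OCc3ccccc3)cc(OC)cc12
F9 | step 11 | 3-Am-8,9-bis(benzyloxy)-2,6-dimethoxyphenanthrene-1,4-dione | COC1=C(N(CCCC(OC)OC)[C@@H](C)c2ccc(OC)cc2)C(=O)c2c(cc(OCc3ccccc3)c3c(OCc4ccccc4)cc(OC)cc23)C1=O
F10 | step 11 | (4R)-3-Am-8,9-bis(benzyloxy)-4-hydroxy-2,6-dimethoxy-4-methylphenanthren-1(4H)-one | COC1=C(N(CCCC(OC)OC)[C@@H](C)c2ccc(OC)cc2)[C@@](O)(C)c2c(cc(OCc3ccccc3)c3c(OCc4ccccc4)cc(OC)cc23)C1=O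
F11 | step 11 | 8,9-di-O-benzyl ether of 19 (4R, aminal S) | COC1=C2N3CCC[C@@H]3O[C@]2(C)c2c(cc(OCc3ccccc3)c3c(OCc4ccccc4)cc(OC)cc23)C1=O
F12 | step 8 | 4-hydroxy-2,3-dimethoxy-4-[7-methoxy-4,5-bis(methoxymethoxy)naphthalen-1-yl]cyclobut-2-en-1-one | O=C1C(OC)=C(OC)C1(O)c1ccc(OCOC)c2c(OCOC)cc(OC)cc12
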